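The data are calculated with made-up constants; the scatter is artificial.

If a flask makes target at a rate that does not follow its charge, I reckon its time in charges turned over.

| flask | solid substrate | gas | remark | time |
|---|---|---|---|---|
| Monday's | 1.1 M | 200 mM (held) | run made earlier |  |
| Friday's | 1.8 M | 200 mM (held) | run made earlier |  |
| flask | 0.80 M | 200 mM (held) |  | 10 h |

| run | time / h | solid substrate / % | target / % |
|---|---|---|---|
| Monday's | 0.833 | 19.3 | 58.4 |
| Monday's | 1.50 | 0.9 | 93.3 |
| Monday's | 2.50 | 0 | 99.8 |
| Monday's | 3.00 | 0.4 | 101.0 |
| Monday's | 4.00 | 0 | 100.1 |
| Monday's | 5.00 | 0 | 99.7 |
| Monday's | 6.00 | 1.0 | 100.3 |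
| Friday's | 0.833 | 49.8 | 36.1 |
| Friday's | 1.50 | 22.9 | 65.0 |
| Friday's | 2.50 | 1.0 | 98.0 |
| Friday's | 3.00 | 0.6 | 98.1 |
| Friday's | 4.00 | 0 | 100.1 |
| Friday's | 5.00 | 0 | 100.2 |
| Friday's | 6.00 | 0 | 98.7 |

(standard deviation of a reading: 1 percentage point)

- as a solid, counted per litre of solution: solid substrate
- at the start none of the solid substrate is in solution
- at the start none of the gas is in solution
- what has only dissolved of solid substrate counts as not reacted
- the reaction counts as stopped when no species that holds the solid substrate changes by six tenths of a point or more over the second half of the time

- at 10 h, what has stopped the reaction, if anything has (for what has run out or reacted, a solid counts together with what of it has only dissolved) (forward and back rates have come level / all of the solid substrate has reacted / it is still moving)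
- part of the solid substrate that has turned into other species by 10 h (what has only dissolved does not count)
- amount of target at 10 h, in percent of the solid substrate charged

Friday's run holds 65.0% target at 1.50 h, which on 1.8 M charged reads as 0.780 M h⁻¹. Monday's run, with 1.1 M charged, reads 0.771 M h⁻¹ at its first reading, so I read target as forming at about one rate in both runs, zero-order in solid substrate while solid stands. The gas is held at the same 200 mM in the new flask, so I carry that rate over. On 0.80 M and 10 h it gives 9.75 turnovers, the turnover count being rate times time divided by charge. But a count has to be read against a run: Monday's run reads 93.3% target at a count of 1.06, and it still reads 100.3% at 6.00 h. The new flask's count lies far beyond one, so I expect its solid substrate to be gone and its target complete.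

The forecast reads: all of the solid substrate has reacted, conversion 100%, target 100%, with “no sign of an equilibrium limit”.

By 10 h, 100% of the flask's solid substrate has turned into other species: all of the solid substrate has reacted. The flask's target stands at 100%. At 0.500 h it holds 48.4% target, and the turnover count for that time is 48.8% of the charge.

    solid substrate ⇌ dissolved substrate, rate k1*(cs1 - [dissolved substrate]) while solid is left; crystals form when [dissolved substrate] > cs1 (solubility = 0.240 M, k = 0.299 s⁻¹)
    dissolved substrate + reagent → target (k = 0.696 L mol⁻¹ s⁻¹)
    reagent → side product (k = 1.03 s⁻¹)
    gas ⇌ reagent, rate k4*(csat - [reagent]) (kL = 0.00779 s⁻¹)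

The neighbour flask, left until 4.0 h, has a count of 3.90, past one, so I expect complete target there too. Computed, that neighbour flask holds >99.9% target, with 0% of its solid substrate left, solid or dissolved.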